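## Plan

- **Cuts (retrosynthesis):** first the late adjustments (CHO from the isopropenyl CH3, the C3 acetate, the tiglate, the side-chain carbinol from a C5 acetyl group and that from a C5 ester). Then the benzene ring is cut at C7a–C3a and C5–C4 (CO2 put back), then the ether bond O1–C2, then the C3–alkyne bond (to 3-methylbut-2-enal and an ethynyl Grignard reagent).
- **Enabling feature:** the benzene ring carries O1 on C7a and an oxidised carbon on C5, para to it. These are C3 and C6 of a 3-alkoxy-2-pyrone-6-carboxylate, and O1–C2–C3 of the dihydrofuran ring is a three-atom tether ending in the alkyne carbons that become C3a and C4.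
- **Forward order:** open chain with both ring stereocentres, then ether link to the pyrone, then one thermal step that closes the dihydrofuran ring and the benzene ring together, then side-chain work.
- **Stereochemistry:** C3 and C2 come from a Sharpless kinetic-resolution epoxidation (erythro); C2 is inverted in the Mitsunobu etherification (threo, which becomes cis in the ring). The side-chain carbinol comes from a Noyori transfer hydrogenation.
- **Strengthening:** an allyl pyron-3-yl ether can undergo a Claisen shift to pyrone C4 at the temperature of the cycloaddition, so the isopropenyl group is held as its oxirane during the hot step and restored directly afterwards.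

Key step: step 8

Remark: acid 7 is taken as purchasable (it is the known dehydration product of galactaric acid). Remark: the oxirane carbon made in step 7 is formed as both epimers, carried through 10–12 and erased in step 9, so the SMILES of 10–12 leave it open. Atom labels (O1, C2, C3, C3a, C4, C5, C7a) follow the 2,3-dihydrobenzofuran numbering of the target.

## Route

Step 1
Reactants: 1 3-methylbut-2-enal; 2 ethynylmagnesium bromide
Product: 3 rac-5-methylhex-4-en-1-yn-3-ol
Conditions: THF, 0 °C; aq. NH4Cl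
Reagents that add atoms: none
Why: Grignard 1,2-addition of a hard alkynyl nucleophile to the enal carbonyl should give the alkynyl allyl carbinol as a racemate, which is resolved in the next step.

Step 2
Reactants: 3 rac-5-methylhex-4-en-1-yn-3-ol
Product: 4 (1S)-1-[(2S)-3,3-dimethyloxiran-2-yl]prop-2-yn-1-ol
Conditions: Ti(OiPr)4 (0.15 equiv), L-(+)-diisopropyl tartrate (0.2 equiv), t-BuOOH (0.45 equiv), 4 Å molecular sieves, CH2Cl2, −20 °C
Reagents that add atoms: tert-butyl hydroperoxide, CC(C)(C)OO
Why: Sharpless kinetic resolution: with the L-(+)-tartrate the (R)-carbinol should be epoxidised much faster than its mirror image and give the erythro epoxy alcohol, so the reagent fixes the oxirane centre and selects the carbinol centre (at most half of 3 can be used; the (S)-alcohol stays behind).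

Step 3
Reactants: 4 (1S)-1-[(2S)-3,3-dimethyloxiran-2-yl]prop-2-yn-1-ol
Product: 5 tert-butyl{[(1S)-1-[(2S)-3,3-dimethyloxiran-2-yl]prop-2-yn-1-yl]oxy}dimethylsilane
Conditions: TBSCl, imidazole, DMF, rt
Reagents that add atoms: tert-butyldimethylsilyl chloride, CC(C)(C)[Si](C)(C)Cl
Why: Imidazole-promoted silylation of a secondary alcohol; the silyl ether tolerates the amide base, the Mitsunobu step and the hot step, and does not eliminate as an ester could.

Step 4
Reactants: 5 tert-butyl{[(1S)-1-[(2S)-3,3-dimethyloxiran-2-yl]prop-2-yn-1-yl]oxy}dimethylsilane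
Product: 6 (3R,4S)-4-[(tert-butyldimethylsilyl)oxy]-2-methylhex-1-en-5-yn-3-ol
Conditions: diethylaluminium 2,2,6,6-tetramethylpiperidide (4 equiv, from 2,2,6,6-tetramethylpiperidine, n-BuLi, Et2AlCl), toluene, 0 °C → rt; aq. NH4Cl
Reagents that add atoms: none
Why: Base-induced isomerisation of an epoxide to an allylic alcohol (syn β-elimination in the aluminium-bound epoxide): a proton of a geminal methyl group is removed and the C–O bond at the CH carbon is untouched, so the erythro relationship is kept; the excess reagent covers reversible metalation of the alkyne C–H.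

Step 5
Reactants: 7 3-hydroxy-2-oxo-2H-pyran-6-carboxylic acid
Product: 8 ethyl 3-hydroxy-2-oxo-2H-pyran-6-carboxylate
Conditions: EtOH, H2SO4 (cat.), reflux
Reagents that add atoms: ethanol, CCO
Why: Fischer esterification; 2-pyrone carboxylic acids are routinely esterified under acid catalysis, and the enolic 3-hydroxyl stays free as the acidic partner for step 6.

Step 6
Reactants: 6 (3R,4S)-4-[(tert-butyldimethylsilyl)oxy]-2-methylhex-1-en-5-yn-3-ol; 8 ethyl 3-hydroxy-2-oxo-2H-pyran-6-carboxylate
Product: 9 ethyl 3-{[(3S,4S)-4-[(tert-butyldimethylsilyl)oxy]-2-methylhex-1-en-5-yn-3-yl]oxy}-2-oxo-2H-pyran-6-carboxylate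
Conditions: PPh3, DIAD, THF, 0 °C → rt
Reagents that add atoms: none
Why: Mitsunobu etherification with the acidic enolic hydroxyl of the pyrone as pronucleophile; SN2 displacement of the oxyphosphonium group inverts the carbinol (3R to 3S) and so turns the erythro into the threo arrangement needed for the cis ring.

Step 7
Reactants: 9 ethyl 3-{[(3S,4S)-4-[(tert-butyldimethylsilyl)oxy]-2-methylhex-1-en-5-yn-3-yl]oxy}-2-oxo-2H-pyran-6-carboxylate
Product: 10 ethyl 3-{[(1R,2S)-2-[(tert-butyldimethylsilyl)oxy]-1-(2-methyloxiran-2-yl)but-3-yn-1-yl]oxy}-2-oxo-2H-pyran-6-carboxylate (both oxirane epimers)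
Conditions: mCPBA, NaHCO3, CH2Cl2, 0 °C → rt
Reagents that add atoms: 3-chloroperbenzoic acid, OOC(=O)c1cccc(Cl)c1
Why: Prilezhaev epoxidation: the peracid should attack only the isolated 1,1-disubstituted alkene (the electron-poor pyrone and the terminal alkyne are far less nucleophilic), which removes the allyl vinyl ether before heating; the new oxirane centre is uncontrolled and is erased in step 9.

Step 8
Reactants: 10 ethyl 3-{[(1R,2S)-2-[(tert-butyldimethylsilyl)oxy]-1-(2-methyloxiran-2-yl)but-3-yn-1-yl]oxy}-2-oxo-2H-pyran-6-carboxylate (both oxirane epimers)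
Product: 12 ethyl (2R,3S)-3-[(tert-butyldimethylsilyl)oxy]-2-(2-methyloxiran-2-yl)-2,3-dihydro-1-benzofuran-5-carboxylate (both oxirane epimers), via bridged lactone cycloadduct 11 (not isolated)
Conditions: 1,2-dichlorobenzene (0.01 M), BHT (cat.), 160 °C, sealed tube, argon
Reagents that add atoms: none
Why: Thermal intramolecular [4+2] cycloaddition in which C3 and C6 of the 2-pyrone are the diene termini and the tethered alkyne is the 2π partner forms C7a–C3a and C5–C4 and gives the 2-oxabicyclo[2.2.2]octadienone 11, which then loses CO2 by retro-[4+2]. The closest known reaction type is the intramolecular 2-pyrone–alkyne Diels–Alder/decarboxylation benzannulation, together with the alkynyloxy-tethered azadiene cycloadditions that build dihydrofuran-fused arenes in the same way. The dihydrofuran ring (O1, C2, C3, C3a, C7a) closes in the fused mode of a tether anchored at a diene terminus, and the six-membered carbocycle closes through the two new σ bonds and becomes the benzene ring on cycloreversion. No lasting stereocentre is created (the bridgeheads of 11 disappear, so both facial approaches converge), and C2 and C3 are spectators on the tether, their threo relation becoming cis. The step needs regio- and periselectivity: the three-atom tether lets the inner alkyne carbon reach only pyrone C3, so the ester must end on C5 para to O1, and with the isopropenyl group stored as an oxirane there is no allyl vinyl ether left for a [3,3] shift to pyrone C4. The silyl ether at C3, unlike an ester, should not be lost by thermal elimination to a benzofuran.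

Step 9
Reactants: 12 ethyl (2R,3S)-3-[(tert-butyldimethylsilyl)oxy]-2-(2-methyloxiran-2-yl)-2,3-dihydro-1-benzofuran-5-carboxylate (both oxirane epimers)
Product: 13 ethyl (2S,3S)-3-[(tert-butyldimethylsilyl)oxy]-2-(prop-1-en-2-yl)-2,3-dihydro-1-benzofuran-5-carboxylate
Conditions: Zn dust, NaI, NaOAc, AcOH/THF, 0 °C → rt
Reagents that add atoms: none
Why: Reductive deoxygenation of an oxirane through its iodohydrin (iodide opens the buffered epoxide at the CH2 terminus, zinc then eliminates iodide and hydroxide); both epimers converge on the isopropenyl compound, and the silyl ether, the ester and the ring stereocentres are not involved.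

Step 10
Reactants: 13 ethyl (2S,3S)-3-[(tert-butyldimethylsilyl)oxy]-2-(prop-1-en-2-yl)-2,3-dihydro-1-benzofuran-5-carboxylate
Product: 15 1-[(2S,3S)-3-[(tert-butyldimethylsilyl)oxy]-2-(prop-1-en-2-yl)-2,3-dihydro-1-benzofuran-5-yl]ethan-1-one, via Weinreb amide 14 (not isolated)
Conditions: MeNH(OMe)·HCl (1.5 equiv), i-PrMgCl (3.0 equiv), THF, −20 °C; then MeMgBr (2 equiv), 0 °C; aq. NH4Cl
Reagents that add atoms: methylmagnesium bromide, C[Mg]Br
Why: Weinreb ketone synthesis in one flask: the magnesium amide converts the aryl ester into the N-methoxy-N-methylamide, whose chelated adduct with MeMgBr cannot add a second time and releases the methyl ketone on work-up.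

Step 11
Reactants: 15 1-[(2S,3S)-3-[(tert-butyldimethylsilyl)oxy]-2-(prop-1-en-2-yl)-2,3-dihydro-1-benzofuran-5-yl]ethan-1-one
Product: 16 (1R)-1-[(2S,3S)-3-[(tert-butyldimethylsilyl)oxy]-2-(prop-1-en-2-yl)-2,3-dihydro-1-benzofuran-5-yl]ethan-1-ol
Conditions: RuCl[(R,R)-TsDPEN](p-cymene) (1 mol %), HCO2H/Et3N (5:2), CH2Cl2, 30 °C
Reagents that add atoms: none
Why: Noyori asymmetric transfer hydrogenation of an aryl methyl ketone: the (R,R)-diamine catalyst should deliver hydride to the Si face and give the (R)-carbinol under reagent control, with the isolated alkene and the remote ring stereocentres unaffected.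

Step 12
Reactants: 16 (1R)-1-[(2S,3S)-3-[(tert-butyldimethylsilyl)oxy]-2-(prop-1-en-2-yl)-2,3-dihydro-1-benzofuran-5-yl]ethan-1-ol; 17 tiglic acid
Product: 18 (1R)-1-[(2S,3S)-3-[(tert-butyldimethylsilyl)oxy]-2-(prop-1-en-2-yl)-2,3-dihydro-1-benzofuran-5-yl]ethyl (2E)-2-methylbut-2-enoate
Conditions: DCC, DMAP (cat.), CH2Cl2, 0 °C → rt
Reagents that add atoms: none
Why: Steglich esterification: acylation takes place at oxygen, so the benzylic carbinol keeps its configuration, and the thermodynamically preferred (E)-geometry of the tigloyl group is not at risk.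

Step 13
Reactants: 18 (1R)-1-[(2S,3S)-3-[(tert-butyldimethylsilyl)oxy]-2-(prop-1-en-2-yl)-2,3-dihydro-1-benzofuran-5-yl]ethyl (2E)-2-methylbut-2-enoate
Product: 19 (1R)-1-[(2S,3S)-3-hydroxy-2-(prop-1-en-2-yl)-2,3-dihydro-1-benzofuran-5-yl]ethyl (2E)-2-methylbut-2-enoate
Conditions: Bu4NF (1.2 equiv), AcOH (1.2 equiv), THF, 0 °C → rt
Reagents that add atoms: none
Why: Fluoride-mediated desilylation, buffered with acetic acid so that the benzylic ester is not cleaved and the liberated benzylic alcohol is not dehydrated.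

Step 14
Reactants: 19 (1R)-1-[(2S,3S)-3-hydroxy-2-(prop-1-en-2-yl)-2,3-dihydro-1-benzofuran-5-yl]ethyl (2E)-2-methylbut-2-enoate
Product: 20 (1R)-1-[(2S,3S)-3-(acetyloxy)-2-(prop-1-en-2-yl)-2,3-dihydro-1-benzofuran-5-yl]ethyl (2E)-2-methylbut-2-enoate
Conditions: Ac2O, pyridine, DMAP (cat.), CH2Cl2, 0 °C
Reagents that add atoms: acetic anhydride, CC(=O)OC(C)=O
Why: DMAP-catalysed acetylation of the secondary alcohol under basic conditions, with retention at C3 and no acid that could trigger elimination to the benzofuran.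

Step 15
Reactants: 20 (1R)-1-[(2S,3S)-3-(acetyloxy)-2-(prop-1-en-2-yl)-2,3-dihydro-1-benzofuran-5-yl]ethyl (2E)-2-methylbut-2-enoate
Product: 22 (1R)-1-[(2S,3S)-3-(acetyloxy)-2-(3-oxoprop-1-en-2-yl)-2,3-dihydro-1-benzofuran-5-yl]ethyl (2E)-2-methylbut-2-enoate, via allylic alcohol 21 (not isolated)
Conditions: SeO2 (1.5 equiv), 1,4-dioxane, 70 °C
Reagents that add atoms: selenium dioxide, O=[Se]=O
Why: Riley allylic oxidation: ene reaction of SeO2 at the electron-rich 1,1-disubstituted alkene and [2,3]-shift give the allylic alcohol, which SeO2 oxidises on to the enal, while the conjugated, electron-poor tigloyl alkene should react far more slowly.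

## Compound list

1 | 3-methylbut-2-enal | CC(C)=CC=O | starting material
2 | ethynylmagnesium bromide | C#C[Mg]Br | starting material
3 | rac-5-methylhex-4-en-1-yn-3-ol | CC(C)=CC(O)C#C | intermediate
4 | (1S)-1-[(2S)-3,3-dimethyloxiran-2-yl]prop-2-yn-1-ol | CC1(C)O[C@H]1[C@@H](O)C#C | intermediate
5 | tert-butyl{[(1S)-1-[(2S)-3,3-dimethyloxiran-2-yl]prop-2-yn-1-yl]oxy}dimethylsilane | CC1(C)O[C@H]1[C@@H](O[Si](C)(C)C(C)(C)C)C#C | intermediate
6 | (3R,4S)-4-[(tert-butyldimethylsilyl)oxy]-2-methylhex-1-en-5-yn-3-ol | C=C(C)[C@@H](O)[C@@H](O[Si](C)(C)C(C)(C)C)C#C | intermediate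
7 | 3-hydroxy-2-oxo-2H-pyran-6-carboxylic acid | O=C(O)C1=CC=C(O)C(=O)O1 | starting material
8 | ethyl 3-hydroxy-2-oxo-2H-pyran-6-carboxylate | CCOC(=O)C1=CC=C(O)C(=O)O1 | intermediate
9 | ethyl 3-{[(3S,4S)-4-[(tert-butyldimethylsilyl)oxy]-2-methylhex-1-en-5-yn-3-yl]oxy}-2-oxo-2H-pyran-6-carboxylate | CCOC(=O)C1=CC=C(O[C@@H](C(C)=C)[C@@H](O[Si](C)(C)C(C)(C)C)C#C)C(=O)O1 | intermediate
10 | ethyl 3-{[(1R,2S)-2-[(tert-butyldimethylsilyl)oxy]-1-(2-methyloxiran-2-yl)but-3-yn-1-yl]oxy}-2-oxo-2H-pyran-6-carboxylate (both oxirane epimers) | CCOC(=O)C1=CC=C(O[C@@H](C2(C)CO2)[C@@H](O[Si](C)(C)C(C)(C)C)C#C)C(=O)O1 | intermediate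
11 | bridged lactone cycloadduct: ethyl 3-oxo-2-oxabicyclo[2.2.2]octa-5,7-diene-1-carboxylate with an oxolane ring fused across C4 and C5 (ring oxygen on C4; 2-methyloxiranyl and silyloxy groups on the two oxolane carbons; either facial isomer, bridgeheads left open) | CCOC(=O)C12OC(=O)C3(C=C1)O[C@@H](C4(C)CO4)[C@@H](O[Si](C)(C)C(C)(C)C)C3=C2 | intermediate (not isolated)
12 | ethyl (2R,3S)-3-[(tert-butyldimethylsilyl)oxy]-2-(2-methyloxiran-2-yl)-2,3-dihydro-1-benzofuran-5-carboxylate (both oxirane epimers) | CC1(CO1)[C@@H]2Oc3ccc(C(=O)OCC)cc3[C@@H]2O[Si](C)(C)C(C)(C)C | intermediate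
13 | ethyl (2S,3S)-3-[(tert-butyldimethylsilyl)oxy]-2-(prop-1-en-2-yl)-2,3-dihydro-1-benzofuran-5-carboxylate | C=C(C)[C@@H]1Oc2ccc(C(=O)OCC)cc2[C@@H]1O[Si](C)(C)C(C)(C)C | intermediate
14 | (2S,3S)-3-[(tert-butyldimethylsilyl)oxy]-N-methoxy-N-methyl-2-(prop-1-en-2-yl)-2,3-dihydro-1-benzofuran-5-carboxamide | C=C(C)[C@@H]1Oc2ccc(C(=O)N(C)OC)cc2[C@@H]1O[Si](C)(C)C(C)(C)C | intermediate (not isolated)
15 | 1-[(2S,3S)-3-[(tert-butyldimethylsilyl)oxy]-2-(prop-1-en-2-yl)-2,3-dihydro-1-benzofuran-5-yl]ethan-1-one | C=C(C)[C@@H]1Oc2ccc(C(C)=O)cc2[C@@H]1O[Si](C)(C)C(C)(C)C | intermediate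
16 | (1R)-1-[(2S,3S)-3-[(tert-butyldimethylsilyl)oxy]-2-(prop-1-en-2-yl)-2,3-dihydro-1-benzofuran-5-yl]ethan-1-ol | C=C(C)[C@@H]1Oc2ccc([C@@H](C)O)cc2[C@@H]1O[Si](C)(C)C(C)(C)C | intermediate
17 | tiglic acid [(2E)-2-methylbut-2-enoic acid] | C/C=C(\C)C(=O)O | starting material
18 | (1R)-1-[(2S,3S)-3-[(tert-butyldimethylsilyl)oxy]-2-(prop-1-en-2-yl)-2,3-dihydro-1-benzofuran-5-yl]ethyl (2E)-2-methylbut-2-enoate | C=C(C)[C@@H]1Oc2ccc([C@@H](C)OC(=O)/C(C)=C/C)cc2[C@@H]1O[Si](C)(C)C(C)(C)C | intermediate
19 | (1R)-1-[(2S,3S)-3-hydroxy-2-(prop-1-en-2-yl)-2,3-dihydro-1-benzofuran-5-yl]ethyl (2E)-2-methylbut-2-enoate | C=C(C)[C@@H]1Oc2ccc([C@@H](C)OC(=O)/C(C)=C/C)cc2[C@@H]1O | intermediate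
20 | (1R)-1-[(2S,3S)-3-(acetyloxy)-2-(prop-1-en-2-yl)-2,3-dihydro-1-benzofuran-5-yl]ethyl (2E)-2-methylbut-2-enoate | C=C(C)[C@@H]1Oc2ccc([C@@H](C)OC(=O)/C(C)=C/C)cc2[C@@H]1OC(C)=O | intermediate
21 | (1R)-1-[(2S,3S)-3-(acetyloxy)-2-(3-hydroxyprop-1-en-2-yl)-2,3-dihydro-1-benzofuran-5-yl]ethyl (2E)-2-methylbut-2-enoate | C=C(CO)[C@@H]1Oc2ccc([C@@H](C)OC(=O)/C(C)=C/C)cc2[C@@H]1OC(C)=O | intermediate (not isolated)
22 | (1R)-1-[(2S,3S)-3-(acetyloxy)-2-(3-oxoprop-1-en-2-yl)-2,3-dihydro-1-benzofuran-5-yl]ethyl (2E)-2-methylbut-2-enoate (CNP0294391.6) | C=C(C=O)[C@@H]1Oc2ccc([C@@H](C)OC(=O)/C(C)=C/C)cc2[C@@H]1OC(C)=O | target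

## Step count and risks

Total: 15 steps. Longest linear sequence: 14 steps (steps 1–4 and 6–15; step 5 is a one-step side branch).

**Step 8 (most likely to fail).** The cycloaddition has to pass through a strained fused transition state, and thermal breakdown of the pyrone ether (oligomerisation through the alkyne, loss of the silyl group) may outrun it. The fallback has the benzene ring present from the start and closes the dihydrofuran ring by C–O bond formation; it sets out from 1 and comes back at 13. Purchased ethyl 4-hydroxy-3-iodobenzoate would be O-allylated (allyl bromide, K2CO3, DMF) to ethyl 3-iodo-4-(prop-2-en-1-yloxy)benzoate F1. Iodine–magnesium exchange (i-PrMgCl·LiCl, THF, −40 °C) and addition to 1 should give racemic ethyl 3-(1-hydroxy-3-methylbut-2-en-1-yl)-4-(prop-2-en-1-yloxy)benzoate F2. The Sharpless kinetic resolution of step 2 (L-(+)-tartrate) should turn its (R)-enantiomer into ethyl 3-[(S)-[(2S)-3,3-dimethyloxiran-2-yl](hydroxy)methyl]-4-(prop-2-en-1-yloxy)benzoate F3. Silylation as in step 3 would give ethyl 3-[(S)-[(tert-butyldimethylsilyl)oxy][(2S)-3,3-dimethyloxiran-2-yl]methyl]-4-(prop-2-en-1-yloxy)benzoate F4, and the aluminium amide of step 4 should open it to ethyl 3-[(1S,2R)-1-[(tert-butyldimethylsilyl)oxy]-2-hydroxy-3-methylbut-3-en-1-yl]-4-(prop-2-en-1-yloxy)benzoate F5. Pd(PPh3)4 with morpholine would remove the allyl group to give the phenol ethyl 3-[(1S,2R)-1-[(tert-butyldimethylsilyl)oxy]-2-hydroxy-3-methylbut-3-en-1-yl]-4-hydroxybenzoate F6. An intramolecular Mitsunobu etherification (PPh3, DIAD, THF) should then close O1–C2 with inversion and give 13.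

**Step 6.** The oxyphosphonium ion of the hindered allylic alcohol may ionise or be attacked at the alkene terminus, which would give the transposed ether, loss of configuration at C2, or elimination. The fallback changes the order of events so that the carbinol is no longer allylic when it is displaced; it sets out from 6 and comes back at 10. Hydroxyl-directed epoxidation of 6 (VO(acac)2, t-BuOOH, CH2Cl2) should give mainly (1S,2S)-2-[(tert-butyldimethylsilyl)oxy]-1-[(2R)-2-methyloxiran-2-yl]but-3-yn-1-ol F7. Its Mitsunobu etherification with 8 would lead directly to 10 (chiefly one oxirane epimer), and step 7 is then not needed.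

**Step 2.** The cis-methyl group at the alkene terminus and the small ethynyl substituent may narrow the rate difference between the two enantiomers and erode the erythro preference, so that 4 forms with low enantiomeric and diastereomeric purity. The fallback fixes the carbinol configuration before the epoxidation; it sets out from 3 and comes back at 4. Oxidation of 3 with MnO2 would give 5-methylhex-4-en-1-yn-3-one F8, and Midland reduction with (R)-Alpine-borane should give (3R)-5-methylhex-4-en-1-yn-3-ol F9. Its Sharpless epoxidation with the L-(+)-tartrate is then the matched case, run to full conversion, in which reagent and substrate both favour 4 and residual (S)-alcohol is left behind.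

## Further compounds

F1 | step 8 | ethyl 3-iodo-4-(prop-2-en-1-yloxy)benzoate | CCOC(=O)c1ccc(OCC=C)c(I)c1
F2 | step 8 | rac-ethyl 3-(1-hydroxy-3-methylbut-2-en-1-yl)-4-(prop-2-en-1-yloxy)benzoate | CCOC(=O)c1ccc(OCC=C)c(C(O)C=C(C)C)c1
F3 | step 8 | ethyl 3-[(S)-[(2S)-3,3-dimethyloxiran-2-yl](hydroxy)methyl]-4-(prop-2-en-1-yloxy)benzoate | CC1(C)O[C@H]1[C@@H](O)c1cc(C(=O)OCC)ccc1OCC=C
F4 | step 8 | ethyl 3-[(S)-[(tert-butyldimethylsilyl)oxy][(2S)-3,3-dimethyloxiran-2-yl]methyl]-4-(prop-2-en-1-yloxy)benzoate | CC1(C)O[C@H]1[C@@H](O[Si](C)(C)C(C)(C)C)c1cc(C(=O)OCC)ccc1OCC=C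
F5 | step 8 | ethyl 3-[(1S,2R)-1-[(tert-butyldimethylsilyl)oxy]-2-hydroxy-3-methylbut-3-en-1-yl]-4-(prop-2-en-1-yloxy)benzoate | C=C(C)[C@@H](O)[C@@H](O[Si](C)(C)C(C)(C)C)c1cc(C(=O)OCC)ccc1OCC=C
F6 | step 8 | ethyl 3-[(1S,2R)-1-[(tert-butyldimethylsilyl)oxy]-2-hydroxy-3-methylbut-3-en-1-yl]-4-hydroxybenzoate | C=C(C)[C@@H](O)[C@@H](O[Si](C)(C)C(C)(C)C)c1cc(C(=O)OCC)ccc1O
F7 | step 6 | (1S,2S)-2-[(tert-butyldimethylsilyl)oxy]-1-[(2R)-2-methyloxiran-2-yl]but-3-yn-1-ol | O[C@H]([C@@]1(C)CO1)[C@@H](O[Si](C)(C)C(C)(C)C)C#C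
F8 | step 2 | 5-methylhex-4-en-1-yn-3-one | CC(C)=CC(=O)C#C
F9 | step 2 | (3R)-5-methylhex-4-en-1-yn-3-ol | CC(C)=C[C@@H](O)C#C
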